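Start from the product E, with X beside it: in the larch run both stand flat from the first reading, at 3.00 h. The candidate steps are D + J to X, D + Q to E, and J to Z.

| setting | cedar | larch | alder | flask |
|---|---|---|---|---|
| D | 0.10 M | 0.10 M | 0.10 M | 0.10 M |
| J | 0.064 M | 0.14 M | 0.095 M | 0.0950 M |
| Q | 0.060 M | 0.060 M | 0.030 M | 0.0600 M |
| remark | run made earlier | run made earlier | run made earlier |  |
| time |  |  |  | 3.0 d |

| run | time / h | D / % | X / % | E / % |
|---|---|---|---|---|
| cedar | 10.0 | 31 | 13 | 60 |
| cedar | 20.0 | 34 | 10 | 61 |
| cedar | 30.0 | 33 | 11 | 58 |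
| cedar | 40.0 | 31 | 9 | 62 |
| larch | 3.00 | 20 | 18 | 61 |
| larch | 8.00 | 24 | 19 | 61 |
| larch | 20.0 | 19 | 19 | 58 |
| larch | 40.0 | 26 | 17 | 59 |
| alder | 3.00 | 54 | 13 | 28 |
| alder | 8.00 | 55 | 14 | 32 |
| alder | 20.0 | 54 | 14 | 27 |
| alder | 40.0 | 57 | 17 | 30 |

(each reading ± 2 percentage points)

- candidate steps: D + J -> X; D + Q -> E; J -> Z

- how much of the D has reacted by 3.0 d
- how much X there is at 3.0 d, in percent of the D charged
- how much E there is at 3.0 d, in percent of the D charged

Reckon the rate alone, in decades (powers of ten). In the larch run, D fell on average by 0.267 h⁻¹ of its charge up to the first reading. Then bound the late rate. Larch D drifts from first to last reading by a size that gives 0.00162 h⁻¹, and that drift is upward, so treat it as noise and take that size as an estimate of any fall the scatter hides. Read so, the larch rate has slowed by some 2.22 decades. Assume both steps of D run as D times a partner. The fall of D itself accounts for 0.699 decades. On this estimate the partners J and Q supply the other 1.52.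

Now take the flask. Q is charged at less than D, so treat Q as the limiting reagent for E. My reckoning is the E ceiling, Emax, the Q charged over the D charged: 60.0 %. Expect the flask to be stopped by 3.0 d, which lies 1.38 decades past the first larch reading.

The forecast gives E 60 % (57 % to 62 %), X 14 % (12 % to 16.5 %) and D reacted 74 % (70 % to 78 %), holding that “Q is fully consumed”.

The flask gives E 60.0 %, X 13.0 % and D reacted 73.0 %.

    D + J → X (k = 0.640 M⁻¹ min⁻¹)
    D + Q → E (k = 2.20 M⁻¹ min⁻¹)
    J → Z (k = 0.290 min⁻¹)

In the flask E stands at 60.0 % by 0.300 d and at 60.0 % at 30.0 d, level with Emax; the length of the run makes no difference to the D reacted. Apply Emax to the neighbour flask, charged with 0.015 M of Q. The ceiling scales with the Q charged, to 15.0 %. That flask gives E 15.0 % and X 15.2 %, and it keeps 69.8 % of its D.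

The readings stem from a simulated flask for an exercise.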